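**Retrosynthetic overview**
1. Core numbering C1–C9 as in bicyclo[3.3.1]nonane (C1 acyl bridgehead, C9 bridging ketone). Ring B (C1–C2–C3–C4–C5–C9) is closed last: C1–C2 and C4–C5 are cut back to a 2-acylcyclohexanone (ring A) plus malonyl dichloride (Effenberger-type [3+3] annulation).
2. Ring A is opened at the key C1–C8 bond to an acyclic β-diketone carrying a 1,1-disubstituted alkene; forward this is a light-driven cobalt-hydride, Conia-ene-type cycloisomerisation.
3. The β-diketone comes from a methyl ketone and (R)-2-methylbutanoic acid by crossed Claisen condensation.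
4. The methyl ketone comes from (1S,2S,4R)-limonene-1,2-diol: geranylation of the isopropenyl methyl group, glycol cleavage, Wittig isopropylidenation.
5. Stereochemistry: C7 is C4 of limonene and the acyl stereocentre is bought with the acid; C8 is relayed from C7 in the cyclisation, and C1 and C5 from C7 in the annulation.

Assumption: the target is handled as the enol tautomer drawn (its SMILES corresponds to 1R,5R,7S,8R with an (R)-2-methylbutanoyl group), and (1S,2S,4R)-limonene-1,2-diol and (R)-2-methylbutanoic acid are taken as commercial.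

**Step 1**
Reactants: 1 (1S,2S,4R)-limonene-1,2-diol
Product: 2 (1S,2S,4R)-4-[(5E)-6,10-dimethylundeca-1,5,9-trien-2-yl]-1-methylcyclohexane-1,2-diol
Conditions: n-BuLi (3.3 equiv), TMEDA, hexane/Et2O, 0 °C to rt, 16 h; geranyl bromide, −78 to 0 °C; H2O
Reagents that add atoms: geranyl bromide, CC(C)=CCC/C(C)=C/CBr
Why: Alkoxide-tolerant allylic lithiation of the isopropenyl methyl group (as in the known metalation of limonene) followed by SN2 alkylation of the symmetric 2-substituted allyllithium with the primary allylic bromide; no stereocentre is formed, and the three existing ones and the E alkene are untouched.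

**Step 2**
Reactants: 2 (1S,2S,4R)-4-[(5E)-6,10-dimethylundeca-1,5,9-trien-2-yl]-1-methylcyclohexane-1,2-diol
Product: 3 (3R)-3-[(5E)-6,10-dimethylundeca-1,5,9-trien-2-yl]-6-oxoheptanal
Conditions: NaIO4, THF/H2O, 0 °C to rt
Reagents that add atoms: none
Why: Malaprade glycol cleavage of the trans-1,2-diol gives the methyl ketone and the aldehyde; the remaining stereocentre (future C7) is not α to either carbonyl and cannot epimerise.

**Step 3**
Reactants: 3 (3R)-3-[(5E)-6,10-dimethylundeca-1,5,9-trien-2-yl]-6-oxoheptanal
Product: 4 (5R)-5-[(5E)-6,10-dimethylundeca-1,5,9-trien-2-yl]-8-methylnon-7-en-2-one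
Conditions: i-PrPPh3I, n-BuLi, THF, 0 °C; then 3, −78 to 0 °C
Reagents that add atoms: isopropyltriphenylphosphonium iodide, CC(C)[P+](c1ccccc1)(c1ccccc1)c1ccccc1.[I-]
Why: Wittig olefination; the non-stabilised ylide reacts with the aldehyde far faster than with the methyl ketone at low temperature and builds the prenyl group, with no stereocentre formed.

**Step 4**
Reactants: 4 (5R)-5-[(5E)-6,10-dimethylundeca-1,5,9-trien-2-yl]-8-methylnon-7-en-2-one; 5 (R)-2-methylbutanoic acid
Product: 7 (3R,9R)-9-[(5E)-6,10-dimethylundeca-1,5,9-trien-2-yl]-3,12-dimethyltridec-11-ene-4,6-dione, via acyl imidazolide 6 (not isolated)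
Conditions: 5, 1,1'-carbonyldiimidazole, THF, rt (gives 6); 4, LiN(SiMe3)2 (3.2 equiv), THF, −78 °C; add 6, −78 to −20 °C; 1 M HCl
Reagents that add atoms: none
Why: Crossed Claisen condensation; kinetic deprotonation at the methyl group, C-acylation by the acyl imidazolide, and storage of the product as its diketonate keep the α-stereocentre of the acyl group from enolising (no new stereocentre).

**Step 5**
Reactants: 7 (3R,9R)-9-[(5E)-6,10-dimethylundeca-1,5,9-trien-2-yl]-3,12-dimethyltridec-11-ene-4,6-dione
Product: 8 (2R)-1-[(5R,6R)-6-[(3E)-4,8-dimethylnona-3,7-dien-1-yl]-2-hydroxy-6-methyl-5-(3-methylbut-2-en-1-yl)cyclohex-1-en-1-yl]-2-methylbutan-1-one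
Conditions: C32H46CoN2O2, the divalent cobalt complex of N,N'-bis(3,5-di-tert-butylsalicylidene)ethane-1,2-diamine (5 mol %), N-phenylbenzo[b]phenothiazine (5 mol %), 2,4,6-collidinium triflate (20 mol %), CH2Cl2, 440 nm LEDs, 0 °C
Reagents that add atoms: none
Why: Proposed new method: a redox-neutral, light-driven cobalt-hydride radical–polar crossover cycloisomerisation (Conia-ene-type Markovnikov hydroalkylation) in which the photoreduced cobalt complex is protonated by the acidic β-diketone to a trivalent cobalt hydride that delivers H• only to the unhindered 1,1-disubstituted alkene (the three trisubstituted alkenes are too hindered), the tertiary C8 radical is captured by divalent cobalt and oxidised by the photocatalyst radical cation to a tetravalent alkylcobalt/tertiary cation, and the tethered diketonate carbon C1 closes the six-membered ring through a chair transition state with the C7 prenyl group and the larger homogeranyl chain equatorial and the new methyl axial, which sets C8; closest known reaction type: Mukaiyama-type hydrogen-atom-transfer hydrofunctionalisation of alkenes under photoredox/cobalt catalysis with O- and N-nucleophiles, and cation–olefin cyclisations terminated by β-dicarbonyl enols, so far not shown for C-alkylation by a 1,3-diketone.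

**Step 6**
Reactants: 8 (2R)-1-[(5R,6R)-6-[(3E)-4,8-dimethylnona-3,7-dien-1-yl]-2-hydroxy-6-methyl-5-(3-methylbut-2-en-1-yl)cyclohex-1-en-1-yl]-2-methylbutan-1-one
Product: 10 (1R,5R,7S,8R)-8-[(3E)-4,8-dimethylnona-3,7-dien-1-yl]-4-hydroxy-8-methyl-1-[(2R)-2-methylbutanoyl]-7-(3-methylbut-2-en-1-yl)bicyclo[3.3.1]non-3-ene-2,9-dione, via bis-silyl dienol ether 9 (not isolated)
Conditions: Me3SiOTf (2.4 equiv), Et3N (2.6 equiv), CH2Cl2, 0 °C, pentane filtration (gives 9); malonyl dichloride, CH2Cl2, −78 to −20 °C; silica gel
Reagents that add atoms: malonyl dichloride, O=C(Cl)CC(Cl)=O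
Why: Effenberger α,α'-annulation run as a [3+3] cyclisation of the 1,3-bis(silyl enol ether): the terminal carbon C5 is acylated first, the tethered acid chloride is then attacked by the C1 silyl enol ether (six-membered Mukaiyama-type C-acylation) to create the triacyl bridgehead, and because C5 equilibrates before closure and the bridge can only span the ring face anti to the C7 prenyl group (the 7-endo bicycle suffers C3/C7 transannular strain), C1 and C5 are both fixed.

**Compound list**
1 | (1S,2S,4R)-1-methyl-4-(prop-1-en-2-yl)cyclohexane-1,2-diol, (+)-limonene-1,2-diol | CC(=C)[C@@H]1CC[C@](C)(O)[C@@H](O)C1 | starting material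
2 | (1S,2S,4R)-4-[(5E)-6,10-dimethylundeca-1,5,9-trien-2-yl]-1-methylcyclohexane-1,2-diol | C=C(CC/C=C(\C)CCC=C(C)C)[C@@H]1CC[C@](C)(O)[C@@H](O)C1 | intermediate
3 | (3R)-3-[(5E)-6,10-dimethylundeca-1,5,9-trien-2-yl]-6-oxoheptanal | C=C(CC/C=C(\C)CCC=C(C)C)[C@@H](CC=O)CCC(C)=O | intermediate
4 | (5R)-5-[(5E)-6,10-dimethylundeca-1,5,9-trien-2-yl]-8-methylnon-7-en-2-one | C=C(CC/C=C(\C)CCC=C(C)C)[C@@H](CC=C(C)C)CCC(C)=O | intermediate
5 | (R)-2-methylbutanoic acid | CC[C@@H](C)C(=O)O | starting material
6 | 1-[(2R)-2-methylbutanoyl]-1H-imidazole (acyl imidazolide) | CC[C@@H](C)C(=O)n1ccnc1 | intermediate (not isolated)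
7 | (3R,9R)-9-[(5E)-6,10-dimethylundeca-1,5,9-trien-2-yl]-3,12-dimethyltridec-11-ene-4,6-dione | CC[C@@H](C)C(=O)CC(=O)CC[C@H](CC=C(C)C)C(=C)CC/C=C(\C)CCC=C(C)C | intermediate
8 | (2R)-1-[(5R,6R)-6-[(3E)-4,8-dimethylnona-3,7-dien-1-yl]-2-hydroxy-6-methyl-5-(3-methylbut-2-en-1-yl)cyclohex-1-en-1-yl]-2-methylbutan-1-one (enol form of the 2-acylcyclohexanone; prenyl and homogeranyl trans, prenyl and methyl cis) | CC[C@@H](C)C(=O)C1=C(O)CC[C@H](CC=C(C)C)[C@@]1(C)CC/C=C(\C)CCC=C(C)C | intermediate
9 | bis(trimethylsilyl) dienol ether of 8 (ring C5=C9 silyl enol ether plus exocyclic Z silyl enol ether at C1; enol ether geometry drawn for definiteness) | CC[C@@H](C)/C(O[Si](C)(C)C)=C1/C(O[Si](C)(C)C)=CC[C@H](CC=C(C)C)[C@@]1(C)CC/C=C(\C)CCC=C(C)C | intermediate (not isolated)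
10 | (1R,5R,7S,8R)-8-[(3E)-4,8-dimethylnona-3,7-dien-1-yl]-4-hydroxy-8-methyl-1-[(2R)-2-methylbutanoyl]-7-(3-methylbut-2-en-1-yl)bicyclo[3.3.1]non-3-ene-2,9-dione, CNP0158147.2 | CC[C@@H](C)C(=O)[C@@]12C(=O)C=C(O)[C@@H](C[C@H](CC=C(C)C)[C@@]1(C)CC/C=C(\C)CCC=C(C)C)C2=O | target

**Step count and risks**
Total step count: 6. Longest linear sequence: 6 steps (1 to 10).

The three steps most likely to fail:

Step 5 (the proposed new step). The risks are capture of the C8 cation by the enol oxygen (a dihydropyran) instead of by C1, binding of the diketonate to cobalt, and weak discrimination between methyl and the CH2 chain at the planar C8 centre. Some C8 epimer is therefore expected and would be removed at the stage of 8. The fallback uses known chemistry, a thermal Conia-ene cyclisation: 7 is heated in degassed o-dichlorobenzene with a trace of 2,6-di-tert-butyl-4-methylphenol at about 230 °C (sealed tube or flow coil). The enol adds across the 1,1-disubstituted alkene through a concerted six-membered hydrogen transfer that holds the =CH2 carbon (the future methyl) over the enol oxygen, i.e. axial, with the chain next to the C7 hydrogen, so the same C8 configuration results. This fallback sets out from 7 and comes back at 8; it makes no new compound (none F0).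

Step 6. The risks are C-acylation at the very hindered C1, O-acylation leading to a pyranone instead of the bridged trione, and some enolisation toward the acyl stereocentre during silylation. The fallback sets out from 8: condensation with bis(2,4,6-trichlorophenyl) malonate in diphenyl ether at about 160 °C acylates C5 and lactonises onto the C9 enol oxygen to give the fused 4-hydroxy-2-pyranone F3. Mg(OMe)2 in MeOH at reflux then opens the lactone and re-closes it by Claisen condensation at C1. This is the known pyranone-to-acylphloroglucinol recyclisation, stopped here at the bridged trione because C1 becomes quaternary. It comes back to the route at 10.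

Step 1. The risks are poor solubility of the dilithium dialkoxide during the allylic lithiation, O-geranylation, and SN2' coupling. The fallback sets out from 1: 2,2-dimethoxypropane with pyridinium p-toluenesulfonate gives the acetonide of 1 F1. Lithiation with n-BuLi/TMEDA and alkylation with geranyl bromide give the geranylated acetonide F2. H5IO6 in Et2O/THF then hydrolyses the acetonide and cleaves the diol in one pot, coming back to the route at 3.

**Further compounds**
F1 | step 1 | acetonide of 1, (3aS,5R,7aS)-2,2,7a-trimethyl-5-(prop-1-en-2-yl)hexahydro-1,3-benzodioxole | CC(=C)[C@@H]1CC[C@]2(C)OC(C)(C)O[C@H]2C1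
F2 | step 1 | geranylated acetonide, (3aS,5R,7aS)-5-[(5E)-6,10-dimethylundeca-1,5,9-trien-2-yl]-2,2,7a-trimethylhexahydro-1,3-benzodioxole | C=C(CC/C=C(\C)CCC=C(C)C)[C@@H]1CC[C@]2(C)OC(C)(C)O[C@H]2C1
F0 | step 5 | none | none
F3 | step 6 | fused 4-hydroxy-2-pyranone, (6S,7R)-7-[(3E)-4,8-dimethylnona-3,7-dien-1-yl]-4-hydroxy-7-methyl-8-[(2R)-2-methylbutanoyl]-6-(3-methylbut-2-en-1-yl)-5,6,7,8-tetrahydro-2H-chromen-2-one (epimers at the acyl-bearing carbon) | CC[C@@H](C)C(=O)C1C2=C(C[C@H](CC=C(C)C)[C@@]1(C)CC/C=C(\C)CCC=C(C)C)C(O)=CC(=O)O2
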